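**Strategy.** Everything rests on cutting the C1–C2 bond of the diterpenyl chain, between the ester-bearing O–CH2 carbon and the vinylic CH of the (2E)-C2=C3(CH3) olefin. One Negishi sp3–sp2 coupling joins the complete linoleate, carried as its (acyloxy)methylzinc iodide, to a C19 (E)-alkenyl iodide that already holds the cyclohexene ring and both trisubstituted olefins. It exploits that the zinc-bearing CH2 has no β-hydrogen and sits beside a zinc-chelating ester oxygen, and it delivers the finished ester with the (2E) geometry intact. The iodide arises from two Cp2ZrCl2-catalysed alkyne carboaluminations; the ring stereocentre comes from a CBS reduction relayed by Claisen rearrangement.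

Key step: step 11

Remark: the ring carbon is (S), the chain olefins are 2E,6E and the acyl chain is 9Z,12Z, as read from the structure; 2,4,4-trimethylcyclohex-2-en-1-one, (4-bromobut-1-yn-1-yl)trimethylsilane and linoleic acid are taken as catalogue compounds.

**Route**

Step 1
Reactants: 1 2,4,4-trimethylcyclohex-2-en-1-one
Product: 2 (1R)-2,4,4-trimethylcyclohex-2-en-1-ol
Conditions: (S)-1-methyl-3,3-diphenyltetrahydro-1H,3H-pyrrolo[1,2-c][1,3,2]oxazaborole ((S)-Me-CBS, 10 mol %), BH3·SMe2 (0.6 equiv), THF, −20 °C; aq. NH4Cl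
Reagents that add atoms: none
Why: Corey–Bakshi–Shibata reduction, in which the ketone should bind the oxazaborolidine boron anti to its larger C2(CH3)=C3 arm so that hydride reaches one carbonyl face only, setting the (R) carbinol by 1,2-reduction.

Step 2
Reactants: 2 (1R)-2,4,4-trimethylcyclohex-2-en-1-ol
Product: 4 ethyl 2-[(1S)-2,6,6-trimethylcyclohex-2-en-1-yl]acetate, via mixed ketene acetal 3 (not isolated)
Conditions: MeC(OEt)3 (6 equiv), EtCO2H (10 mol %), 140 °C, EtOH distilled off
Reagents that add atoms: triethyl orthoacetate, CCOC(C)(OCC)OCC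
Why: Johnson–Claisen rearrangement, a suprafacial [3,3] shift that forms the new C–C bond at C3 on the ring face the C1–O bond leaves, so the (R) carbinol centre should be relayed to the (S) ring carbon beside the gem-dimethyl group while the olefin moves to C1=C2(CH3).

Step 3
Reactants: 4 ethyl 2-[(1S)-2,6,6-trimethylcyclohex-2-en-1-yl]acetate
Product: 5 2-[(1S)-2,6,6-trimethylcyclohex-2-en-1-yl]ethan-1-ol
Conditions: LiAlH4, Et2O, 0 °C; aqueous NaOH work-up
Reagents that add atoms: none
Why: Hydride reduction of an ester to the primary alcohol; the stereocentre is β to the carbonyl and cannot epimerise.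

Step 4
Reactants: 5 2-[(1S)-2,6,6-trimethylcyclohex-2-en-1-yl]ethan-1-ol
Product: 6 (6S)-6-(2-iodoethyl)-1,5,5-trimethylcyclohex-1-ene
Conditions: I2, PPh3, imidazole, CH2Cl2, 0 °C to rt
Reagents that add atoms: iodine, II
Why: Appel-type iodination of an unhindered primary alcohol through the alkoxyphosphonium iodide, buffered by imidazole so the ring olefin should not migrate.

Step 5
Reactants: 6 (6S)-6-(2-iodoethyl)-1,5,5-trimethylcyclohex-1-ene
Product: 7 (6S)-6-(but-3-yn-1-yl)-1,5,5-trimethylcyclohex-1-ene
Conditions: lithium acetylide–ethylenediamine complex, DMSO, 10 °C to rt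
Reagents that add atoms: lithium acetylide (ethylenediamine complex), [Li]C#C
Why: SN2 alkylation of an acetylide by a primary iodide, which should outrun elimination in DMSO and leaves the stereocentre untouched.

Step 6
Reactants: 7 (6S)-6-(but-3-yn-1-yl)-1,5,5-trimethylcyclohex-1-ene
Product: 9 (6S)-6-[(3E)-4-iodo-3-methylbut-3-en-1-yl]-1,5,5-trimethylcyclohex-1-ene, via alkenyldimethylalane 8 (not isolated)
Conditions: Me3Al (2 equiv), Cp2ZrCl2 (0.25 equiv), CH2Cl2, 0 °C to rt; then I2, THF, −30 to 0 °C
Reagents that add atoms: trimethylaluminium, C[Al](C)C; iodine, II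
Why: Cp2ZrCl2-catalysed carboalumination (Negishi methylalumination) adds CH3 and Al syn across the terminal alkyne with Al at the terminal carbon, and iodinolysis with retention should give the (E)-iodide; the trisubstituted ring olefin is inert.

Step 7
Reactants: 9 (6S)-6-[(3E)-4-iodo-3-methylbut-3-en-1-yl]-1,5,5-trimethylcyclohex-1-ene; 10 (4-bromobut-1-yn-1-yl)trimethylsilane
Product: 13 (6S)-1,5,5-trimethyl-6-[(3E)-3-methyloct-3-en-7-yn-1-yl]cyclohex-1-ene, via silylbutynylzinc bromide 11 (not isolated), via silylated enyne 12 (not isolated)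
Conditions: 10, zinc dust, LiCl, THF, 50 °C; then 9, Pd(PPh3)4 (3 mol %), THF, rt; then MeOH, K2CO3, rt
Reagents that add atoms: none
Why: Negishi coupling of a primary alkylzinc halide with an (E)-alkenyl iodide should proceed with retention of olefin geometry, and K2CO3 in methanol then removes the alkynyl silyl group.

Step 8
Reactants: 13 (6S)-1,5,5-trimethyl-6-[(3E)-3-methyloct-3-en-7-yn-1-yl]cyclohex-1-ene
Product: 15 (6S)-6-[(3E,7E)-8-iodo-3,7-dimethylocta-3,7-dien-1-yl]-1,5,5-trimethylcyclohex-1-ene, via dienyldimethylalane 14 (not isolated)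
Conditions: Me3Al (2 equiv), Cp2ZrCl2 (0.25 equiv), CH2Cl2, 0 °C to rt; then I2, THF, −30 to 0 °C
Reagents that add atoms: trimethylaluminium, C[Al](C)C; iodine, II
Why: A second Cp2ZrCl2-catalysed syn carboalumination and iodinolysis with retention should set the second (E)-trisubstituted olefin; both existing trisubstituted olefins are inert.

Step 9
Reactants: 16 (9Z,12Z)-octadeca-9,12-dienoic acid (linoleic acid)
Product: 17 chloromethyl (9Z,12Z)-octadeca-9,12-dienoate
Conditions: ClCH2OSO2Cl (1.2 equiv), NaHCO3, Bu4NHSO4 (10 mol %), CH2Cl2/H2O, 0 °C to rt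
Reagents that add atoms: chloromethyl chlorosulfate, ClCOS(Cl)(=O)=O
Why: Phase-transfer O-alkylation of the carboxylate, in which chlorosulfate leaves in preference to chloride; the skipped diene is untouched.

Step 10
Reactants: 17 chloromethyl (9Z,12Z)-octadeca-9,12-dienoate
Product: 18 iodomethyl (9Z,12Z)-octadeca-9,12-dienoate
Conditions: NaI (2 equiv), acetone, rt, dark
Reagents that add atoms: sodium iodide, [Na+].[I-]
Why: Finkelstein exchange at the activated acyloxymethyl carbon, driven by precipitation of NaCl.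

Step 11
Reactants: 15 (6S)-6-[(3E,7E)-8-iodo-3,7-dimethylocta-3,7-dien-1-yl]-1,5,5-trimethylcyclohex-1-ene; 18 iodomethyl (9Z,12Z)-octadeca-9,12-dienoate
Product: 20 (2E,6E)-3,7-dimethyl-9-[(1S)-2,6,6-trimethylcyclohex-2-en-1-yl]nona-2,6-dien-1-yl (9Z,12Z)-octadeca-9,12-dienoate, via acyloxymethylzinc iodide 19 (not isolated)
Conditions: 18 (1.6 equiv), activated zinc dust, THF, 10–15 °C; then 15, Pd(OAc)2 (3 mol %), SPhos (6 mol %), THF, rt to 40 °C
Reagents that add atoms: none
Why: Zinc should insert into the activated C–I bond of 18 to give the carbonyl-chelated (acyloxy)methylzinc iodide 19; zerovalent palladium then adds to the alkenyl C–I bond of 15, 19 transfers its O–CH2 group to divalent palladium, and reductive elimination forms the C1–C2 bond. The closest known reaction types are the Negishi coupling of primary alkylzinc iodides with (E)-1-iodo-2-methylalkenes and the use of (pivaloyloxy)methylzinc iodide as a hydroxymethyl anion equivalent. No ring is closed and no stereocentre is formed; the ring stereocentre is remote and untouched. The step needs retention of the (2E) geometry, which stereospecific oxidative addition and reductive elimination at the sp2 carbon should secure. It also needs chemoselectivity over the ester, the skipped 9Z,12Z diene and the trisubstituted olefins, which the mild organozinc should secure. The transferred CH2 has no β-hydrogen, so β-hydride elimination cannot compete.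

**Compound list**

1 | 2,4,4-trimethylcyclohex-2-en-1-one | O=C1CCC(C)(C)C=C1C | starting material
2 | (1R)-2,4,4-trimethylcyclohex-2-en-1-ol | O[C@@H]1CCC(C)(C)C=C1C | intermediate
3 | mixed ketene acetal, (6R)-6-[(1-ethoxyethenyl)oxy]-1,3,3-trimethylcyclohex-1-ene (formed in the flask) | C=C(OCC)O[C@@H]1CCC(C)(C)C=C1C | intermediate
4 | ethyl 2-[(1S)-2,6,6-trimethylcyclohex-2-en-1-yl]acetate | CCOC(=O)C[C@@H]1C(C)=CCCC1(C)C | intermediate
5 | 2-[(1S)-2,6,6-trimethylcyclohex-2-en-1-yl]ethan-1-ol | OCC[C@@H]1C(C)=CCCC1(C)C | intermediate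
6 | (6S)-6-(2-iodoethyl)-1,5,5-trimethylcyclohex-1-ene | ICC[C@@H]1C(C)=CCCC1(C)C | intermediate
7 | (6S)-6-(but-3-yn-1-yl)-1,5,5-trimethylcyclohex-1-ene | C#CCC[C@@H]1C(C)=CCCC1(C)C | intermediate
8 | dimethyl{(1E)-2-methyl-4-[(1S)-2,6,6-trimethylcyclohex-2-en-1-yl]but-1-en-1-yl}alane (formed in the flask) | C[Al](C)/C=C(\C)CC[C@@H]1C(C)=CCCC1(C)C | intermediate
9 | (6S)-6-[(3E)-4-iodo-3-methylbut-3-en-1-yl]-1,5,5-trimethylcyclohex-1-ene | I/C=C(\C)CC[C@@H]1C(C)=CCCC1(C)C | intermediate
10 | (4-bromobut-1-yn-1-yl)trimethylsilane | C[Si](C)(C)C#CCCBr | starting material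
11 | [4-(trimethylsilyl)but-3-yn-1-yl]zinc bromide (formed in the flask) | C[Si](C)(C)C#CCC[Zn]Br | intermediate
12 | trimethyl{(5E)-6-methyl-8-[(1S)-2,6,6-trimethylcyclohex-2-en-1-yl]oct-5-en-1-yn-1-yl}silane (formed in the flask) | C[Si](C)(C)C#CCC/C=C(\C)CC[C@@H]1C(C)=CCCC1(C)C | intermediate
13 | (6S)-1,5,5-trimethyl-6-[(3E)-3-methyloct-3-en-7-yn-1-yl]cyclohex-1-ene | C#CCC/C=C(\C)CC[C@@H]1C(C)=CCCC1(C)C | intermediate
14 | dimethyl{(1E,5E)-2,6-dimethyl-8-[(1S)-2,6,6-trimethylcyclohex-2-en-1-yl]octa-1,5-dien-1-yl}alane (formed in the flask) | C[Al](C)/C=C(\C)CC/C=C(\C)CC[C@@H]1C(C)=CCCC1(C)C | intermediate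
15 | (6S)-6-[(3E,7E)-8-iodo-3,7-dimethylocta-3,7-dien-1-yl]-1,5,5-trimethylcyclohex-1-ene | I/C=C(\C)CC/C=C(\C)CC[C@@H]1C(C)=CCCC1(C)C | intermediate
16 | (9Z,12Z)-octadeca-9,12-dienoic acid (linoleic acid) | CCCCC/C=C\C/C=C\CCCCCCCC(=O)O | starting material
17 | chloromethyl (9Z,12Z)-octadeca-9,12-dienoate | CCCCC/C=C\C/C=C\CCCCCCCC(=O)OCCl | intermediate
18 | iodomethyl (9Z,12Z)-octadeca-9,12-dienoate | CCCCC/C=C\C/C=C\CCCCCCCC(=O)OCI | intermediate
19 | {[(9Z,12Z)-octadeca-9,12-dienoyl]oxy}methylzinc iodide (formed in the flask) | CCCCC/C=C\C/C=C\CCCCCCCC(=O)OC[Zn]I | intermediate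
20 | (2E,6E)-3,7-dimethyl-9-[(1S)-2,6,6-trimethylcyclohex-2-en-1-yl]nona-2,6-dien-1-yl (9Z,12Z)-octadeca-9,12-dienoate | CCCCC/C=C\C/C=C\CCCCCCCC(=O)OC/C=C(\C)CC/C=C(\C)CC[C@@H]1C(C)=CCCC1(C)C | target

**Count and risks**

Total step count: 11. Longest linear sequence: 9 (steps 1 to 8, then step 11).

Step 11 is the riskiest. The chelated, electron-poor (acyloxy)methylzinc may transmetalate to palladium too slowly, so that protodemetalation, homocoupling or decay of the zinc reagent by acyl transfer overtakes cross-coupling. The fallback sets out from 15: iodine–lithium exchange (t-BuLi, 2 equiv, Et2O, −78 °C) and trapping of the alkenyllithium with paraformaldehyde should form the same C1–C2 bond with retention of geometry and give (2E,6E)-3,7-dimethyl-9-[(1S)-2,6,6-trimethylcyclohex-2-en-1-yl]nona-2,6-dien-1-ol F1. Carbodiimide esterification of this alcohol with linoleic acid 16 (EDC, DMAP, CH2Cl2, 0 °C to rt) comes back to the route at 20.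

Step 2 is the second risk. Bond formation beside the quaternary ring carbon may be slow, so that acid-promoted dehydration of the allylic alcohol to a diene at 140 °C competes with the rearrangement. The fallback sets out from 2: acetylation (Ac2O, pyridine, DMAP) should give (1R)-2,4,4-trimethylcyclohex-2-en-1-yl acetate F2. Ireland–Claisen rearrangement of its silyl ketene acetal (LDA, Me3SiCl, THF, −78 °C, then 60 °C; dilute acid work-up) should give 2-[(1S)-2,6,6-trimethylcyclohex-2-en-1-yl]acetic acid F3 by the same suprafacial transfer under non-acidic conditions. Reduction with LiAlH4 comes back to the route at 5.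

Step 1 is the third risk. Facial discrimination may be insufficient, or uncatalysed borane reduction may compete, so that the alcohol is formed in low enantiomeric purity and the error is carried to the ring stereocentre. The fallback sets out from 1: Luche reduction (NaBH4, CeCl3·7H2O, MeOH, 0 °C) should give racemic 2,4,4-trimethylcyclohex-2-en-1-ol F4. Kinetic resolution with Burkholderia cepacia lipase and vinyl acetate in MTBE, stopped short of half conversion, should acylate the (R) enantiomer preferentially, as is usual for secondary alcohols with one large and one medium substituent. This should give (1R)-2,4,4-trimethylcyclohex-2-en-1-yl acetate F5 (the same structure as F2) and leave (1S)-2,4,4-trimethylcyclohex-2-en-1-ol F6, which is separated by chromatography. Methanolysis of the acetate (K2CO3, MeOH) comes back to the route at 2.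

**Further compounds**

F1 | step 11 | (2E,6E)-3,7-dimethyl-9-[(1S)-2,6,6-trimethylcyclohex-2-en-1-yl]nona-2,6-dien-1-ol | OC/C=C(\C)CC/C=C(\C)CC[C@@H]1C(C)=CCCC1(C)C
F2 | step 2 | (1R)-2,4,4-trimethylcyclohex-2-en-1-yl acetate | CC(=O)O[C@@H]1CCC(C)(C)C=C1C
F3 | step 2 | 2-[(1S)-2,6,6-trimethylcyclohex-2-en-1-yl]acetic acid | OC(=O)C[C@@H]1C(C)=CCCC1(C)C
F4 | step 1 | racemic 2,4,4-trimethylcyclohex-2-en-1-ol | OC1CCC(C)(C)C=C1C
F5 | step 1 | (1R)-2,4,4-trimethylcyclohex-2-en-1-yl acetate | CC(=O)O[C@@H]1CCC(C)(C)C=C1C
F6 | step 1 | (1S)-2,4,4-trimethylcyclohex-2-en-1-ol | O[C@H]1CCC(C)(C)C=C1C
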